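## Retrosynthetic overview

1. Target ⇒ (CH2 ⇐ C=O) an o‑hydroxybenzophenone. The 4‑hydroxybenzyl arm is traced back to a 4‑hydroxybenzoyl group, whose carbonyl is what tells the two ring oxygens apart (OH next to it, OMe para to it).
2. Benzophenone ⇒ Friedel–Crafts aroylation with ortho‑demethylation of the symmetric 2‑(3,5‑dimethoxyphenethyl)phenol using 4‑acetoxybenzoyl chloride. C2 and C6 are identical by symmetry, so the only regiochemical question is C2 versus C4.
3. Bibenzyl ⇒ deoxybenzoin (Wolff–Kishner).
4. Key disconnection, ArC(=O)–CH2Ar′ ⇒ carbene‑bound acyl anion of 3,5‑dimethoxybenzaldehyde plus the parent o‑quinone methide, released from 2‑(tosylmethyl)phenol (made from salicyl alcohol). Two normally electrophilic carbons are joined by polarity reversal, and the target's own 2′‑OH is the activating group.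
5. No ring is formed. All three benzene rings are bought (A = central ring, B = 2‑hydroxyphenyl, C = 4‑hydroxyphenyl) and joined in the order B–A (key step), then A–C.

Assumption: the target has no stereocentre (it is achiral), so no enantiocontrol is needed and no SMILES carries a stereodescriptor.

## Route

Step 1
Reactants: 1 2-(hydroxymethyl)phenol (salicyl alcohol)
Product: 2 2-[(4-methylbenzenesulfonyl)methyl]phenol
Conditions: TolSO2Na (1.5 equiv), conc. HCl (1.5 equiv), AcOH/H2O 1:1, 50 °C, 6 h
Reagents that add atoms: sodium 4-methylbenzenesulfinate, Cc1ccc(cc1)S(=O)[O-].[Na+]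
Why: Acid-promoted SN1-type benzylic substitution through the o-hydroxybenzyl cation (protonated o-quinone methide), in which the soft sulfinate sulfur alkylates to give the bench-stable sulfone; no stereocentre is formed.

Step 2
Reactants: 2 2-[(4-methylbenzenesulfonyl)methyl]phenol, 3 3,5-dimethoxybenzaldehyde
Product: 6 1-(3,5-dimethoxyphenyl)-2-(2-hydroxyphenyl)ethan-1-one, via o-quinone methide 4 (not isolated), via Breslow intermediate 5 (not isolated)
Conditions: 3 (1.5 equiv), 2-(pentafluorophenyl)-6,7-dihydro-5H-pyrrolo[2,1-c][1,2,4]triazol-2-ium tetrafluoroborate (20 mol %), Cs2CO3 (1.3 equiv), 4 Å MS, THF, 25 → 40 °C, 2 added over 3 h; then cold 1 M HCl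
Reagents that add atoms: none
Why: Proposed new method: Cs2CO3 deprotonates 2 and expels sulfinate to release the parent o-quinone methide 4 reversibly and at low concentration, while the triazolylidene turns 3 into the nucleophilic Breslow intermediate 5, whose acyl-anion carbon adds 1,4 (Stetter-type) to the exocyclic CH2 of 4 with rearomatisation before the adduct collapses to ketone 6 and free carbene (homo-benzoin of 3 is reversible and drains into 6); the closest known reaction types are carbene-derived acyl-anion additions to fluoride-generated o-quinone methides, NHC-catalysed aldehyde additions to aza-o-quinone methides and p-quinone methides, and NHC annulations of sulfone-derived o-quinone methides; no stereocentre is formed.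

Step 3
Reactants: 6 1-(3,5-dimethoxyphenyl)-2-(2-hydroxyphenyl)ethan-1-one
Product: 8 2-[2-(3,5-dimethoxyphenyl)ethyl]phenol, via hydrazone 7 (not isolated)
Conditions: N2H4·H2O (6 equiv), KOH (4 equiv), diethylene glycol, 130 °C, 2 h, then distil to 200 °C, 4 h; 2 M HCl
Reagents that add atoms: none
Why: Wolff–Kishner reduction (Huang-Minlon procedure), in which hydrazone 7 is deprotonated and loses N2 to leave the methylene, under basic conditions that avoid the acid-induced cyclodehydration of the 2-hydroxybenzyl ketone to a 2-arylbenzofuran and leave the phenol (as phenoxide) and both methyl ethers intact.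

Step 4
Reactants: 8 2-[2-(3,5-dimethoxyphenyl)ethyl]phenol, 9 4-(chlorocarbonyl)phenyl acetate (4-acetoxybenzoyl chloride)
Product: 13 (4-hydroxyphenyl){2-hydroxy-6-[2-(2-hydroxyphenyl)ethyl]-4-methoxyphenyl}methanone, via aryl ester 10 (not isolated), via dimethoxy ketone 11 (not isolated), via phenolic triester 12 (not isolated)
Conditions: 9 (2.4 equiv), AlCl3 (6 equiv), CH2Cl2, 0 → 40 °C, 16 h; ice/1 M HCl; then 2 M NaOH aq., THF, rt, 2 h; 2 M HCl
Reagents that add atoms: none
Why: Friedel–Crafts acylation with chelation-controlled demethylation, in which the phenol is first aroylated (10), the acylium then attacks C2 of the dimethoxy ring (identical to C6 by symmetry, para to one OMe and less hindered than C4 between the two OMe groups) to give 11, AlCl3 chelated between the new C=O and the ortho OMe cleaves only that ether (12), and hydroxide finally removes all three aryl esters so that any partial ester cleavage converges on 13.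

Step 5
Reactants: 13 (4-hydroxyphenyl){2-hydroxy-6-[2-(2-hydroxyphenyl)ethyl]-4-methoxyphenyl}methanone
Product: 14 2-[(4-hydroxyphenyl)methyl]-3-[2-(2-hydroxyphenyl)ethyl]-5-methoxyphenol (target)
Conditions: Et3SiH (5 equiv), TFA/CH2Cl2 1:1, 0 °C → rt, 12 h (13 added slowly); aq. NaHCO3
Reagents that add atoms: none
Why: Ionic hydrogenation, in which the protonated diaryl ketone is reduced through a benzhydryl cation strongly stabilised by the ortho-OH, para-OMe and para′-OH groups, so two hydride transfers from Et3SiH stop cleanly at the diarylmethane and leave the phenols and the methyl ether untouched.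

## Compound list

1 | 2-(hydroxymethyl)phenol (salicyl alcohol) | OCc1ccccc1O | starting material
2 | 2-[(4-methylbenzenesulfonyl)methyl]phenol | Cc1ccc(cc1)S(=O)(=O)Cc1ccccc1O | intermediate
3 | 3,5-dimethoxybenzaldehyde | COc1cc(C=O)cc(OC)c1 | starting material
4 | 6-methylidenecyclohexa-2,4-dien-1-one (parent o-quinone methide) | C=C1C=CC=CC1=O | intermediate
5 | (3,5-dimethoxyphenyl)[2-(pentafluorophenyl)-6,7-dihydro-5H-pyrrolo[2,1-c][1,2,4]triazol-3(2H)-ylidene]methanol (Breslow intermediate) | COc1cc(cc(OC)c1)C(O)=C1N(N=C2CCCN12)c1c(F)c(F)c(F)c(F)c1F | intermediate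
6 | 1-(3,5-dimethoxyphenyl)-2-(2-hydroxyphenyl)ethan-1-one | COc1cc(cc(OC)c1)C(=O)Cc1ccccc1O | intermediate
7 | 2-[2-(3,5-dimethoxyphenyl)-2-hydrazinylideneethyl]phenol (hydrazone) | COc1cc(cc(OC)c1)C(=NN)Cc1ccccc1O | intermediate
8 | 2-[2-(3,5-dimethoxyphenyl)ethyl]phenol | COc1cc(CCc2ccccc2O)cc(OC)c1 | intermediate
9 | 4-(chlorocarbonyl)phenyl acetate | CC(=O)Oc1ccc(cc1)C(Cl)=O | starting material
10 | 2-[2-(3,5-dimethoxyphenyl)ethyl]phenyl 4-acetoxybenzoate | COc1cc(CCc2ccccc2OC(=O)c2ccc(OC(C)=O)cc2)cc(OC)c1 | intermediate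
11 | 2-{2-[2-(4-acetoxybenzoyl)-3,5-dimethoxyphenyl]ethyl}phenyl 4-acetoxybenzoate | COc1cc(OC)c(C(=O)c2ccc(OC(C)=O)cc2)c(CCc2ccccc2OC(=O)c2ccc(OC(C)=O)cc2)c1 | intermediate
12 | 2-{2-[2-(4-acetoxybenzoyl)-3-hydroxy-5-methoxyphenyl]ethyl}phenyl 4-acetoxybenzoate | COc1cc(O)c(C(=O)c2ccc(OC(C)=O)cc2)c(CCc2ccccc2OC(=O)c2ccc(OC(C)=O)cc2)c1 | intermediate
13 | (4-hydroxyphenyl){2-hydroxy-6-[2-(2-hydroxyphenyl)ethyl]-4-methoxyphenyl}methanone | COc1cc(O)c(C(=O)c2ccc(O)cc2)c(CCc2ccccc2O)c1 | intermediate
14 | 2-[(4-hydroxyphenyl)methyl]-3-[2-(2-hydroxyphenyl)ethyl]-5-methoxyphenol | COc1cc(O)c(Cc2ccc(O)cc2)c(CCc2ccccc2O)c1 | target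

## Step count and risks

Total step count: 5. Longest linear sequence: 5 steps (1 → 2 → 6 → 8 → 13 → 14).

The three steps most likely to fail:

Step 2 (key step). The parent o-quinone methide is very reactive: it can oligomerise, O-alkylate phenoxides, alkylate the acidic CH2 of 6 a second time, or alkylate the carbene. The direct aldehyde variant with this precursor is also an extrapolation. The fallback makes the same bond with a stoichiometric acyl-anion equivalent and sets out from 3. Propane-1,3-dithiol and BF3·OEt2 in CH2Cl2 give 2-(3,5-dimethoxyphenyl)-1,3-dithiane F1. Lithiation (n-BuLi, THF, −40 °C) and alkylation with commercial 1-(benzyloxy)-2-(bromomethyl)benzene give 2-{[2-(benzyloxy)phenyl]methyl}-2-(3,5-dimethoxyphenyl)-1,3-dithiane F2. Raney nickel in refluxing ethanol desulfurises this to 1-(benzyloxy)-2-[2-(3,5-dimethoxyphenyl)ethyl]benzene F3, and H2 over Pd/C in ethyl acetate removes the benzyl ether. The fallback comes back to the route at 8, replacing steps 1 to 3.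

Step 4. The aroylation could go partly to C4, the aryl esters could undergo Fries chemistry, or the ortho-demethylation could stop short. The fallback installs the one-carbon unit first and sets out from 8. Vilsmeier–Haack formylation (POCl3, DMF, 0 → 60 °C, aq. NaOAc) gives 2-[2-(2-hydroxyphenyl)ethyl]-4,6-dimethoxybenzaldehyde F4. BCl3 (CH2Cl2, −78 → 0 °C) cleaves only the methoxy group next to the aldehyde and gives 2-hydroxy-6-[2-(2-hydroxyphenyl)ethyl]-4-methoxybenzaldehyde F5. 4-(Benzyloxy)phenylmagnesium bromide (3.5 equiv, THF, 0 °C) gives racemic 2-{[4-(benzyloxy)phenyl](hydroxy)methyl}-3-[2-(2-hydroxyphenyl)ethyl]-5-methoxyphenol F6. H2 over Pd/C in EtOAc/AcOH then removes both the doubly activated benzhydrylic hydroxyl and the benzyl ether. The fallback comes back to the route at 14, replacing steps 4 and 5.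

Step 3. KOH at 200 °C may partly cleave the methyl ethers or give azine. The fallback is a mild hydride reduction of a sulfonylhydrazone and sets out from 6. Tosylhydrazide in ethanol at 70 °C gives N′-[1-(3,5-dimethoxyphenyl)-2-(2-hydroxyphenyl)ethylidene]-4-methylbenzenesulfonohydrazide F7. Catecholborane (CHCl3, 0 °C → rt) followed by NaOAc·3H2O at reflux reduces it to the methylene compound. The fallback comes back to the route at 8.

## Further compounds

F1 | step 2 | 2-(3,5-dimethoxyphenyl)-1,3-dithiane | COc1cc(cc(OC)c1)C1SCCCS1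
F2 | step 2 | 2-{[2-(benzyloxy)phenyl]methyl}-2-(3,5-dimethoxyphenyl)-1,3-dithiane | COc1cc(cc(OC)c1)C1(Cc2ccccc2OCc2ccccc2)SCCCS1
F3 | step 2 | 1-(benzyloxy)-2-[2-(3,5-dimethoxyphenyl)ethyl]benzene | COc1cc(CCc2ccccc2OCc2ccccc2)cc(OC)c1
F4 | step 4 | 2-[2-(2-hydroxyphenyl)ethyl]-4,6-dimethoxybenzaldehyde | COc1cc(OC)c(C=O)c(CCc2ccccc2O)c1
F5 | step 4 | 2-hydroxy-6-[2-(2-hydroxyphenyl)ethyl]-4-methoxybenzaldehyde | COc1cc(O)c(C=O)c(CCc2ccccc2O)c1
F6 | step 4 | 2-{[4-(benzyloxy)phenyl](hydroxy)methyl}-3-[2-(2-hydroxyphenyl)ethyl]-5-methoxyphenol (racemic) | COc1cc(O)c(C(O)c2ccc(OCc3ccccc3)cc2)c(CCc2ccccc2O)c1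
F7 | step 3 | N′-[1-(3,5-dimethoxyphenyl)-2-(2-hydroxyphenyl)ethylidene]-4-methylbenzenesulfonohydrazide | COc1cc(cc(OC)c1)C(Cc1ccccc1O)=NNS(=O)(=O)c1ccc(C)cc1
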